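**Retrosynthetic overview**

1. Ring numbering: C1 = ketone carbon, C2=C3 = ring alkene, C4 = carbon bearing OAc and the C8 chain, C5 = carbon bearing the (Z)-pentenyl group. The end game is only acetylation of C4–OH and adjustment of the chain terminus (CH2OSi to CO2H).
2. Enabling feature: C1(=O)–C5(H)–C4(O) is a β-oxy ketone (aldol retron) inside a five-membered carbocycle whose C2=C3 bond is necessarily cis. Cleaving C4–C5 therefore leads to a (Z)-ene-1,4-dione mono-enol, a 1,4-dioxygenated pentadienyl system C4–C3–C2–C1–C5.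
3. That enol can be stored regiospecifically in a five-membered oxygen ring, a γ-ylidenebutenolide (lactone C=O = C4, ring O = oxygen of C1, exocyclic =CH = C5), which is an achiral, flat C10 compound.
4. Key disconnection C4–CH2(chain): a C8 alkyllithium plus the lactone carbonyl. In the same operation the oxygen ring opens and the carbocycle closes (C4–C5, conrotatory 4π) under a chiral phosphoric acid, which sets C4 and C5.
5. The butenolide comes from (Z)-3-iodoacrylic acid and (Z)-hept-4-en-1-yne (Sonogashira/5-exo-dig). Ring order: the temporary oxygen ring first (step 3), the carbocycle second (step 6) at its expense.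

Key step: step 6

Assumption: the sense of induction of (R)-TRIP, which is (R)-3,3'-bis(2,4,6-triisopropylphenyl)-1,1'-binaphthyl-2,2'-diyl hydrogen phosphate, in step 6 cannot be derived from precedent with certainty; the (R)-acid is written, and its commercial (S)-antipode would be taken if the opposite sense is found.

**Route**

Step 1
Reactants: 1 (Z)-pent-2-en-1-ol
Product: 2 (Z)-1-bromopent-2-ene
Conditions: CBr4, PPh3, CH2Cl2, 0 °C
Reagents that add atoms: carbon tetrabromide BrC(Br)(Br)Br
Why: Appel reaction: SN2 displacement of the alkoxyphosphonium ion at the primary allylic carbon under neutral conditions should give the bromide without allylic shift and without loss of the Z geometry.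

Step 2
Reactants: 2 (Z)-1-bromopent-2-ene; 3 ethynylmagnesium bromide (excess, 0.5 M in THF)
Product: 4 (Z)-hept-4-en-1-yne
Conditions: CuCl (5 mol %), THF, 0 to 40 °C
Reagents that add atoms: none
Why: Copper-catalysed allyl–alkynyl coupling of an alkynyl Grignard reagent, which attacks the unhindered primary carbon of the allylic bromide (SN2, Z geometry kept), while the excess of 3 suppresses a second alkylation of the product alkyne.

Step 3
Reactants: 4 (Z)-hept-4-en-1-yne; 5 (Z)-3-iodoprop-2-enoic acid
Product: 7 (5Z)-5-[(3Z)-hex-3-en-1-ylidene]furan-2(5H)-one, via enynoic acid 6 (not isolated)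
Conditions: Pd(PPh3)4 (5 mol %), CuI (5 mol %), Et3N, MeCN, 23 °C
Reagents that add atoms: none
Why: Sonogashira coupling followed in the same flask by metal-catalysed 5-exo-dig lactonisation of the (Z)-enynoic acid, a known tandem entry to (Z)-γ-ylidenebutenolides in which anti addition of carboxylate and metal across the alkyne sets the exocyclic Z geometry.

Step 4
Reactants: 8 8-bromooctan-1-ol
Product: 9 (8-bromooctyloxy)(tert-butyl)diphenylsilane
Conditions: TBDPSCl, imidazole, DMF, 23 °C
Reagents that add atoms: tert-butyl(chloro)diphenylsilane CC(C)(C)[Si](Cl)(c1ccccc1)c1ccccc1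
Why: Standard silylation of a primary alcohol; the tert-butyldiphenylsilyl ether is chosen because it should survive t-BuLi, the acids of step 6 and the Lewis acid of step 7.

Step 5
Reactants: 9 (8-bromooctyloxy)(tert-butyl)diphenylsilane
Product: 10 tert-butyl(8-iodooctyloxy)diphenylsilane
Conditions: NaI, acetone, reflux
Reagents that add atoms: sodium iodide [Na+].[I-]
Why: Finkelstein reaction driven by precipitation of NaBr, needed because only the primary iodide undergoes clean lithium–iodine exchange.

Step 6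
Reactants: 10 tert-butyl(8-iodooctyloxy)diphenylsilane; 7 (5Z)-5-[(3Z)-hex-3-en-1-ylidene]furan-2(5H)-one
Product: 15 (4R,5S)-4-[8-(tert-butyldiphenylsilyloxy)octyl]-4-hydroxy-5-[(Z)-pent-2-en-1-yl]cyclopent-2-en-1-one, via organolithium 11 (not isolated), via lithium lactolate 12 (not isolated), via hemiketal 13 (not isolated), via keto-dienol 14 (not isolated)
Conditions: 10, t-BuLi (2.05 equiv), Et2O–pentane, −78 °C; cannulated into 7, Et2O–toluene, −90 °C; HCl (1.0 equiv, 2 M in Et2O), −90 °C; (R)-TRIP (10 mol %), toluene, −78 to −30 °C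
Reagents that add atoms: none
Why: Proposed new method: alkyllithium 11 adds to the lactone carbonyl of 7 (the future C4, which forms the C4–CH2 bond) to give lactolate 12, and after neutralisation hemiketal 13 opens to keto-dienol 14, in which the old ring oxygen is the enol oxygen on C1 and the old exocyclic carbon is the nucleophilic C5. Bridged between P=O and P–OH of the chiral phosphoric acid, 14 behaves as a 1,4-dihydroxypentadienyl cation (C4–C3–C2–C1–C5) and closes the carbocycle at C4–C5 by a thermally allowed conrotatory 4π electrocyclisation, formally a 5-(enolendo)-exo-trig aldol addition, which is the ring-forming event of the Piancatelli rearrangement and of the allene oxide to 12-oxophytodienoic acid cyclisation. The closest known reaction types are the addition of Grignard reagents to benzylidenephthalide and to enol lactones (Fujimoto–Belleau reaction: addition, ring opening, aldol closure), the organolithium addition and acid quench variant of the Nazarov cyclisation, and the chiral phosphoric acid catalysed aza-Piancatelli rearrangement; their union on a γ-ylidenebutenolide, with oxygen instead of nitrogen at C4, is what is new. Relative configuration: the Z-ylidene geometry of 7 places the pentenyl group outward on C5 and the acid-bound oxygen sits outward on C4, so conrotation sets them trans and the two carbon chains cis, as in Piancatelli products of 5-alkylfurylcarbinols. Absolute configuration: the racemic hemiketal centre of 12 and 13 is erased on ring opening, and the phosphate pocket that is hydrogen-bonded to both hydroxyls should select one of the two enantiomeric conrotatory senses to give 4R,5S. The step needs 1,2-addition in preference to 1,4- and 1,6-addition and to deprotonation of the doubly allylic CH2 (hard alkyllithium, ether solvent, very low temperature, inverse addition), and it needs the enol on the pentenyl side only, which the enol-lactone C=C of 7 stores and which the free ene-dione, having two nearly identical α-CH2 groups, could not provide.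

Step 7
Reactants: 15 (4R,5S)-4-[8-(tert-butyldiphenylsilyloxy)octyl]-4-hydroxy-5-[(Z)-pent-2-en-1-yl]cyclopent-2-en-1-one
Product: 16 (1R,5S)-1-[8-(tert-butyldiphenylsilyloxy)octyl]-4-oxo-5-[(Z)-pent-2-en-1-yl]cyclopent-2-en-1-yl acetate
Conditions: Ac2O, Sc(OTf)3 (2 mol %), MeCN, −20 °C
Reagents that add atoms: acetic anhydride CC(=O)OC(C)=O
Why: Lewis acid catalysed acylation with Sc(OTf)3 and Ac2O, a known method for hindered tertiary alcohols, works without amine base and so should avoid C5 epimerisation and E1cB loss of the new acetate, and it touches no stereocentre.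

Step 8
Reactants: 16 (1R,5S)-1-[8-(tert-butyldiphenylsilyloxy)octyl]-4-oxo-5-[(Z)-pent-2-en-1-yl]cyclopent-2-en-1-yl acetate
Product: 17 (1R,5S)-1-(8-hydroxyoctyl)-4-oxo-5-[(Z)-pent-2-en-1-yl]cyclopent-2-en-1-yl acetate
Conditions: HF·pyridine, THF, 0 to 23 °C
Reagents that add atoms: none
Why: Fluoride-induced cleavage of the silyl ether under weakly acidic conditions, which the enone, the tertiary acetate, the Z-alkene and the epimerisable C5 centre should tolerate.

Step 9
Reactants: 17 (1R,5S)-1-(8-hydroxyoctyl)-4-oxo-5-[(Z)-pent-2-en-1-yl]cyclopent-2-en-1-yl acetate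
Product: 19 8-{(1R,5S)-1-acetoxy-4-oxo-5-[(Z)-pent-2-en-1-yl]cyclopent-2-en-1-yl}octanoic acid, via aldehyde 18 (not isolated)
Conditions: TEMPO (20 mol %), PhI(OAc)2 (2.2 equiv), MeCN–H2O, 23 °C
Reagents that add atoms: water O
Why: Oxoammonium oxidation (TEMPO/PhI(OAc)2) in aqueous acetonitrile takes the primary alcohol through aldehyde 18 and its hydrate to the acid at weakly acidic pH, so that no base ever meets the C5–H/C4–OAc pair.

**Compound list**

1 | (Z)-pent-2-en-1-ol | CC/C=C\CO | starting material
2 | (Z)-1-bromopent-2-ene | CC/C=C\CBr | intermediate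
3 | ethynylmagnesium bromide | C#C[Mg]Br | starting material
4 | (Z)-hept-4-en-1-yne | CC/C=C\CC#C | intermediate
5 | (Z)-3-iodoprop-2-enoic acid | OC(=O)/C=C\I | starting material
6 | (2Z,7Z)-deca-2,7-dien-4-ynoic acid | CC/C=C\CC#C/C=C\C(=O)O | intermediate
7 | (5Z)-5-[(3Z)-hex-3-en-1-ylidene]furan-2(5H)-one | CC/C=C\C/C=C1/C=CC(=O)O1 | intermediate
8 | 8-bromooctan-1-ol | OCCCCCCCCBr | starting material
9 | (8-bromooctyloxy)(tert-butyl)diphenylsilane | CC(C)(C)[Si](OCCCCCCCCBr)(c1ccccc1)c1ccccc1 | intermediate
10 | tert-butyl(8-iodooctyloxy)diphenylsilane | CC(C)(C)[Si](OCCCCCCCCI)(c1ccccc1)c1ccccc1 | intermediate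
11 | 8-(tert-butyldiphenylsilyloxy)octyllithium | [Li]CCCCCCCCO[Si](C(C)(C)C)(c1ccccc1)c1ccccc1 | intermediate
12 | lithium (5Z)-2-[8-(tert-butyldiphenylsilyloxy)octyl]-5-[(3Z)-hex-3-en-1-ylidene]-2,5-dihydrofuran-2-olate (racemic at C2) | CC/C=C\C/C=C1/C=CC([O-])(CCCCCCCCO[Si](C(C)(C)C)(c2ccccc2)c2ccccc2)O1.[Li+] | intermediate
13 | (5Z)-2-[8-(tert-butyldiphenylsilyloxy)octyl]-5-[(3Z)-hex-3-en-1-ylidene]-2,5-dihydrofuran-2-ol (racemic at C2) | CC/C=C\C/C=C1/C=CC(O)(CCCCCCCCO[Si](C(C)(C)C)(c2ccccc2)c2ccccc2)O1 | intermediate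
14 | (10Z,12Z,15Z)-1-(tert-butyldiphenylsilyloxy)-12-hydroxyoctadeca-10,12,15-trien-9-one | CC/C=C\C/C=C(O)/C=C\C(=O)CCCCCCCCO[Si](C(C)(C)C)(c1ccccc1)c1ccccc1 | intermediate
15 | (4R,5S)-4-[8-(tert-butyldiphenylsilyloxy)octyl]-4-hydroxy-5-[(Z)-pent-2-en-1-yl]cyclopent-2-en-1-one (OH trans to pentenyl) | CC/C=C\C[C@@H]1C(=O)C=C[C@@]1(CCCCCCCCO[Si](C(C)(C)C)(c2ccccc2)c2ccccc2)O | intermediate
16 | (1R,5S)-1-[8-(tert-butyldiphenylsilyloxy)octyl]-4-oxo-5-[(Z)-pent-2-en-1-yl]cyclopent-2-en-1-yl acetate | CC/C=C\C[C@@H]1C(=O)C=C[C@@]1(CCCCCCCCO[Si](C(C)(C)C)(c2ccccc2)c2ccccc2)OC(C)=O | intermediate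
17 | (1R,5S)-1-(8-hydroxyoctyl)-4-oxo-5-[(Z)-pent-2-en-1-yl]cyclopent-2-en-1-yl acetate | CC/C=C\C[C@@H]1C(=O)C=C[C@@]1(CCCCCCCCO)OC(C)=O | intermediate
18 | (1R,5S)-4-oxo-1-(8-oxooctyl)-5-[(Z)-pent-2-en-1-yl]cyclopent-2-en-1-yl acetate | CC/C=C\C[C@@H]1C(=O)C=C[C@@]1(CCCCCCCC=O)OC(C)=O | intermediate
19 | 8-{(1R,5S)-1-acetoxy-4-oxo-5-[(Z)-pent-2-en-1-yl]cyclopent-2-en-1-yl}octanoic acid | CC/C=C\C[C@@H]1C(=O)C=C[C@@]1(CCCCCCCC(=O)O)OC(C)=O | target

Total step count: 9
Longest linear sequence: 7 (steps 1, 2, 3, 6, 7, 8, 9)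

**Steps most likely to fail**

**Step 6 (proposed method).**
- What may go wrong: premature anionic ring closure of the lactolate before the chiral acid is present, which would lose enantiocontrol.
- What may go wrong: proton abstraction from the doubly allylic CH2, or a second addition, in place of clean mono-addition to the carbonyl.
- What may go wrong: tautomerisation of the dienol ahead of ring closure, which would lose the regiochemical memory.
- What may go wrong: weak selection between the two conrotatory senses.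
- Fallback (known chemistry): the same C4–CH2 bond is made by 1,2-addition to a ring that is already closed. It sets out from iodide 10 and comes back at alcohol 15. Organolithium 11, made as in step 6, is added at −78 °C to commercial (R)-4-(tert-butyldimethylsilyloxy)cyclopent-2-en-1-one. Attack anti to the silyloxy group should give (1S,4R)-4-(tert-butyldimethylsilyloxy)-1-[8-(tert-butyldiphenylsilyloxy)octyl]cyclopent-2-en-1-ol F1. Pyridine-buffered HF·pyridine at 0 °C frees only the secondary alcohol, giving (1S,4R)-1-[8-(tert-butyldiphenylsilyloxy)octyl]cyclopent-2-ene-1,4-diol F2. MnO2 then oxidises the secondary allylic alcohol to (S)-4-[8-(tert-butyldiphenylsilyloxy)octyl]-4-hydroxycyclopent-2-en-1-one F3. TESOTf and 2,6-lutidine give (S)-4-[8-(tert-butyldiphenylsilyloxy)octyl]-4-(triethylsilyloxy)cyclopent-2-en-1-one F4. LDA at −78 °C forms the cross-conjugated lithium enolate F5, which is alkylated at C5 with bromide 2 anti to the bulky silyloxy group. This should give (4R,5S)-4-[8-(tert-butyldiphenylsilyloxy)octyl]-5-[(Z)-pent-2-en-1-yl]-4-(triethylsilyloxy)cyclopent-2-en-1-one F6. Brief treatment with buffered HF·pyridine removes the triethylsilyl group and returns 15.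

**Step 7.**
- What may go wrong: slow acylation of the hindered tertiary alcohol, so that Lewis acid induced enolisation (C5 epimerisation), retro-aldol ring opening or cleavage of the silyl ether compete.
- Fallback: the oxidation level at C1 is lowered for a time so that C5–H is no longer acidic. It sets out from 15 and comes back at 16. Luche reduction (NaBH4, CeCl3·7H2O, MeOH, −78 °C), with hydride attack anti to the pentenyl group, should give (1R,4R,5R)-1-[8-(tert-butyldiphenylsilyloxy)octyl]-5-[(Z)-pent-2-en-1-yl]cyclopent-2-ene-1,4-diol F7; the configuration of the new carbinol centre is of no consequence. Exhaustive acetylation (Ac2O, Et3N, DMAP, CH2Cl2) gives (1R,4R,5R)-1-[8-(tert-butyldiphenylsilyloxy)octyl]-5-[(Z)-pent-2-en-1-yl]cyclopent-2-ene-1,4-diyl diacetate F8. K2CO3 in MeOH at 0 °C cleaves only the secondary allylic acetate to give (1R,4R,5R)-1-[8-(tert-butyldiphenylsilyloxy)octyl]-4-hydroxy-5-[(Z)-pent-2-en-1-yl]cyclopent-2-en-1-yl acetate F9. Dess–Martin periodinane buffered with NaHCO3 restores the enone and returns 16.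

**Step 3.**
- What may go wrong: competition of 6-endo-dig with 5-exo-dig closure, and base- or metal-induced migration of the skipped enyne unsaturation into conjugation during the tandem process.
- Fallback: the coupling and the ring closure are uncoupled, and the closure is handed to another metal. It sets out from enyne 4 and comes back at butenolide 7. Sonogashira coupling of 4 with commercial ethyl (Z)-3-iodoacrylate gives ethyl (2Z,7Z)-deca-2,7-dien-4-ynoate F10. LiOH in aqueous THF gives acid 6, now isolated. AgNO3 (10 mol %) in acetone closes it 5-exo-dig to 7.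

**Further compounds**

F1 | step 6 | (1S,4R)-4-(tert-butyldimethylsilyloxy)-1-[8-(tert-butyldiphenylsilyloxy)octyl]cyclopent-2-en-1-ol | C1[C@@H](O[Si](C)(C)C(C)(C)C)C=C[C@@]1(CCCCCCCCO[Si](C(C)(C)C)(c2ccccc2)c2ccccc2)O
F2 | step 6 | (1S,4R)-1-[8-(tert-butyldiphenylsilyloxy)octyl]cyclopent-2-ene-1,4-diol | C1[C@@H](O)C=C[C@@]1(CCCCCCCCO[Si](C(C)(C)C)(c2ccccc2)c2ccccc2)O
F3 | step 6 | (S)-4-[8-(tert-butyldiphenylsilyloxy)octyl]-4-hydroxycyclopent-2-en-1-one | C1C(=O)C=C[C@@]1(CCCCCCCCO[Si](C(C)(C)C)(c2ccccc2)c2ccccc2)O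
F4 | step 6 | (S)-4-[8-(tert-butyldiphenylsilyloxy)octyl]-4-(triethylsilyloxy)cyclopent-2-en-1-one | C1C(=O)C=C[C@@]1(CCCCCCCCO[Si](C(C)(C)C)(c2ccccc2)c2ccccc2)O[Si](CC)(CC)CC
F5 | step 6 | cross-conjugated lithium enolate of F4 | C1=C([O-])C=C[C@@]1(CCCCCCCCO[Si](C(C)(C)C)(c2ccccc2)c2ccccc2)O[Si](CC)(CC)CC.[Li+]
F6 | step 6 | (4R,5S)-4-[8-(tert-butyldiphenylsilyloxy)octyl]-5-[(Z)-pent-2-en-1-yl]-4-(triethylsilyloxy)cyclopent-2-en-1-one | CC/C=C\C[C@@H]1C(=O)C=C[C@@]1(CCCCCCCCO[Si](C(C)(C)C)(c2ccccc2)c2ccccc2)O[Si](CC)(CC)CC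
F7 | step 7 | (1R,4R,5R)-1-[8-(tert-butyldiphenylsilyloxy)octyl]-5-[(Z)-pent-2-en-1-yl]cyclopent-2-ene-1,4-diol | CC/C=C\C[C@@H]1[C@H](O)C=C[C@@]1(CCCCCCCCO[Si](C(C)(C)C)(c2ccccc2)c2ccccc2)O
F8 | step 7 | (1R,4R,5R)-1-[8-(tert-butyldiphenylsilyloxy)octyl]-5-[(Z)-pent-2-en-1-yl]cyclopent-2-ene-1,4-diyl diacetate | CC/C=C\C[C@@H]1[C@H](OC(C)=O)C=C[C@@]1(CCCCCCCCO[Si](C(C)(C)C)(c2ccccc2)c2ccccc2)OC(C)=O
F9 | step 7 | (1R,4R,5R)-1-[8-(tert-butyldiphenylsilyloxy)octyl]-4-hydroxy-5-[(Z)-pent-2-en-1-yl]cyclopent-2-en-1-yl acetate | CC/C=C\C[C@@H]1[C@H](O)C=C[C@@]1(CCCCCCCCO[Si](C(C)(C)C)(c2ccccc2)c2ccccc2)OC(C)=O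
F10 | step 3 | ethyl (2Z,7Z)-deca-2,7-dien-4-ynoate | CC/C=C\CC#C/C=C\C(=O)OCC
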